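**The vessels.** Tank elm runs at steady state with a mean residence time of 6.0 min, and closed flask larch runs for the same 6.0 min.

| setting | elm | larch |
|---|---|---|
| substrate | 0.10 M | 0.10 M |
| remark | one stirred flow tank at steady state, fed with the mixture as stated, mean residence time 6.0 min | everything together in a closed stirred flask, run for 6.0 min |
| time |  | 6.0 min |

    substrate ⇌ intermediate A (K1 = 11, k1 = 0.0026 /s)
    intermediate A → decomposed reagent (k2 = 9.6 × 10⁻⁴ /s)
    intermediate D → target (k3 = 0.0034 /s)
    substrate → intermediate B (k4 = 0.0077 /s)
    intermediate B → intermediate C (k5 = 0.0057 /s)
    intermediate C → intermediate D (k6 = 0.045 /s)

- the set-up with the highest amount of target at the outlet or at the end, in percent of the substrate put in ("none" if the first two lie within 2 percentage points) (elm / larch / none)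
- amount of target at the outlet or at the end, in percent of the substrate put in, elm
- amount of target at the outlet or at the end, in percent of the substrate put in, larch

**Two times.** Each step has one species on its left, so you can reckon in fractions of the charge. Target ends the chain from substrate through intermediate B, intermediate C and intermediate D. Set two times side by side: the time on offer, 6.0 min, and the chain time, the sum of the mean lifetimes along that chain, with both exits counted for substrate, 9.81 min. Their ratio is 0.611.

**My reckoning.** In larch, every drop gets exactly 6.0 min. In elm, drops stay for a spread of times around that mean, and the long stayers carry target. The time on offer is shorter than the chain time, so I expect that spread to cost elm little, and the two to lie close. Going stage by stage through elm, and setting aside the return from intermediate A, I get 20.5% of the charge. I do not reckon larch.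

**The forecast.** It gave 20.8% for elm, above my figure, and 21.9% for larch, so its choice is none: “the two land about a point apart”.

**The result.** Elm gives 20.8% and larch 21.8%, which are 1 percentage point apart, inside the margin of 2 points, so the answer is none. Larch has not come to rest at 6.0 min, with 18.1% as intermediate A and 17.8% as intermediate B. At ten times the time, the ratio to the chain time is 6.12. Larch then holds 78.5% as target at 60.0 min, while elm at ten times the residence time gives 66.4%, so larch leads by 12 points.

(The rate constants were chosen freely; the rest is arithmetic.)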